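The 20-membered ring is opened at the diaryl ether bond between C4 of ring C (the hydroxylated bibenzyl ring) and the oxygen on ring D. The feature exploited is that this ring C carbon lies ortho to the free hydroxyl at C3: the hydroxyl is carried as a formyl group, which activates a fluorine at C4 for SNAr. The precursor is an open-chain bis(bibenzyl) with a silyl-protected ring D phenol and a 4-fluoro-3-formylphenyl ring C, assembled by two hydroboration/Suzuki couplings. Fluoride unmasks the phenoxide and closes the macrocycle in one operation; a Baeyer–Villiger oxidation then turns the activating formyl group into the phenol.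

Key step: step 6

Remark: ring A is the methoxy-bearing ring, ring B the para-linked phenoxy ring, ring C the hydroxyl-bearing ring and ring D the meta-linked ring. The target has no stereocentre. 3-Vinylphenol is assumed to be available as the stabilised commercial monomer.

Step 1
Reactants: 1 3-vinylphenol
Product: 2 triisopropyl(3-vinylphenoxy)silane
Conditions: TIPSCl, imidazole, DMF, 0 °C to rt
Reagents that add atoms: triisopropylsilyl chloride (TIPSCl), CC(C)[Si](Cl)(C(C)C)C(C)C
Why: Imidazole-promoted O-silylation of a phenol; the bulky TIPS ether should survive the ylide and the aqueous phosphate couplings and is the group that fluoride removes in the key step.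

Step 2
Reactants: 3 5-bromo-2-methoxyphenol; 4 4-fluorobenzaldehyde
Product: 5 4-(5-bromo-2-methoxyphenoxy)benzaldehyde
Conditions: K2CO3, DMF, 120 °C
Reagents that add atoms: none
Why: SNAr (addition–elimination) of the phenoxide of 3 on the para-formyl-activated C–F bond of 4 should form the ring A–O–ring B ether, the unactivated C–Br bond staying intact.

Step 3
Reactants: 2 triisopropyl(3-vinylphenoxy)silane; 5 4-(5-bromo-2-methoxyphenoxy)benzaldehyde
Product: 7 4-[2-methoxy-5-[2-[3-(triisopropylsilyloxy)phenyl]ethyl]phenoxy]benzaldehyde, via alkylborane 6 (not isolated)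
Conditions: 2, 9-BBN, THF, 0 °C to rt; then aq. K3PO4, 5, Pd(dppf)Cl2 (cat.), DMF, 60 °C
Reagents that add atoms: none
Why: Terminal-selective hydroboration of the styrene with 9-BBN followed by B-alkyl Suzuki–Miyaura coupling at the aryl bromide should give the ring D–CH2CH2–ring A link directly at the saturated level, the aqueous base converting residual B–H and the borane into borates that spare the aldehyde.

Step 4
Reactants: 7 4-[2-methoxy-5-[2-[3-(triisopropylsilyloxy)phenyl]ethyl]phenoxy]benzaldehyde
Product: 8 triisopropyl[3-[2-[4-methoxy-3-(4-vinylphenoxy)phenyl]ethyl]phenoxy]silane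
Conditions: Ph3PCH3Br (1.3 equiv), KOtBu (1.2 equiv), THF, 0 °C to rt
Reagents that add atoms: methyltriphenylphosphonium bromide, C[P+](c1ccccc1)(c1ccccc1)c1ccccc1.[Br-]
Why: Wittig methylenation of the aryl aldehyde with the preformed unstabilised ylide (no excess alkoxide, so the silyl ether is not attacked) should give the ring B styrene.

Step 5
Reactants: 8 triisopropyl[3-[2-[4-methoxy-3-(4-vinylphenoxy)phenyl]ethyl]phenoxy]silane; 9 5-bromo-2-fluorobenzaldehyde
Product: 11 2-fluoro-5-[2-[4-[2-methoxy-5-[2-[3-(triisopropylsilyloxy)phenyl]ethyl]phenoxy]phenyl]ethyl]benzaldehyde, via alkylborane 10 (not isolated)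
Conditions: 8, 9-BBN (1.1 equiv), THF, rt; then aq. K3PO4, 9, Pd(dppf)Cl2 (cat.), DMF, 50 °C
Reagents that add atoms: none
Why: A second hydroboration/B-alkyl Suzuki–Miyaura coupling should join ring B to ring C through oxidative addition at the C–Br bond of 9 only, the C–F bond and the formyl group being inert to mild aqueous phosphate at this temperature.

Step 6
Reactants: 11 2-fluoro-5-[2-[4-[2-methoxy-5-[2-[3-(triisopropylsilyloxy)phenyl]ethyl]phenoxy]phenyl]ethyl]benzaldehyde
Product: 13 macrocyclic aldehyde (the pakyonol macrocycle with CHO in place of the ring C hydroxyl), via caesium phenoxide 12 (not isolated)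
Conditions: CsF (5 equiv), 4 Å molecular sieves, DMSO, slow addition of 11 to a final 2 mM, 110 °C
Reagents that add atoms: none
Why: Fluoride cleaves the aryl silyl ether of 11 to phenoxide 12, which adds to ring C at the fluorine-bearing carbon para to the ethano bridge; the Meisenheimer anion is stabilised by the ortho formyl group and expels fluoride (intramolecular SNAr). The closest known reaction type is the fluoride-mediated SNAr macrocyclisation of phenols onto ortho-activated aryl fluorides used for macrocyclic diaryl ethers. The 20-membered ring is closed end to end by addition–elimination at an aromatic carbon under high dilution. No stereocentre is formed. The step needs cyclisation to outrun intermolecular etherification and needs attack at the ring carbon instead of the carbonyl: slow addition at about 2 mM and the folded diaryl ether and bibenzyl hinges should secure the first, the reversibility of hemiacetal formation the second. Regiochemistry is unambiguous because 11 holds a single latent phenoxide and a single activated C–F bond.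

Step 7
Reactants: 13 macrocyclic aldehyde
Product: 15 pakyonol, via aryl formate 14 (not isolated)
Conditions: mCPBA, CH2Cl2, 0 °C to rt; then K2CO3 (cat.), MeOH, rt
Reagents that add atoms: mCPBA (3-chloroperoxybenzoic acid), OOC(=O)c1cccc(Cl)c1
Why: Baeyer–Villiger (Dakin-type) oxidation, in which the electron-rich aryl group carrying the ortho aryloxy substituent migrates in the Criegee intermediate to give the aryl formate, whose methanolysis should release the ring C phenol.

Compound list
1 | 3-vinylphenol | C=Cc1cccc(O)c1 | starting material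
2 | triisopropyl(3-vinylphenoxy)silane | C=Cc1cccc(O[Si](C(C)C)(C(C)C)C(C)C)c1 | intermediate
3 | 5-bromo-2-methoxyphenol | COc1ccc(Br)cc1O | starting material
4 | 4-fluorobenzaldehyde | O=Cc1ccc(F)cc1 | starting material
5 | 4-(5-bromo-2-methoxyphenoxy)benzaldehyde | COc1ccc(Br)cc1Oc1ccc(C=O)cc1 | intermediate
6 | 9-[2-[3-(triisopropylsilyloxy)phenyl]ethyl]-9-borabicyclo[3.3.1]nonane (formed in the flask) | CC(C)[Si](Oc1cccc(CCB2C3CCCC2CCC3)c1)(C(C)C)C(C)C | intermediate
7 | 4-[2-methoxy-5-[2-[3-(triisopropylsilyloxy)phenyl]ethyl]phenoxy]benzaldehyde | COc1ccc(CCc2cccc(O[Si](C(C)C)(C(C)C)C(C)C)c2)cc1Oc1ccc(C=O)cc1 | intermediate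
8 | triisopropyl[3-[2-[4-methoxy-3-(4-vinylphenoxy)phenyl]ethyl]phenoxy]silane | COc1ccc(CCc2cccc(O[Si](C(C)C)(C(C)C)C(C)C)c2)cc1Oc1ccc(C=C)cc1 | intermediate
9 | 5-bromo-2-fluorobenzaldehyde | O=Cc1cc(Br)ccc1F | starting material
10 | B-alkyl-9-borabicyclo[3.3.1]nonane from 8 (boron on the terminal carbon of the former vinyl group; formed in the flask) | COc1ccc(CCc2cccc(O[Si](C(C)C)(C(C)C)C(C)C)c2)cc1Oc1ccc(CCB2C3CCCC2CCC3)cc1 | intermediate
11 | 2-fluoro-5-[2-[4-[2-methoxy-5-[2-[3-(triisopropylsilyloxy)phenyl]ethyl]phenoxy]phenyl]ethyl]benzaldehyde | COc1ccc(CCc2cccc(O[Si](C(C)C)(C(C)C)C(C)C)c2)cc1Oc1ccc(CCc2ccc(F)c(C=O)c2)cc1 | intermediate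
12 | caesium phenoxide of desilylated 11 (formed in the flask) | [Cs+].COc1ccc(CCc2cccc([O-])c2)cc1Oc1ccc(CCc2ccc(F)c(C=O)c2)cc1 | intermediate
13 | macrocyclic aldehyde: 20-membered bis(bibenzyl) diether, ring C carrying CHO at C3 and the ring D oxygen at C4 | COc1ccc2cc1Oc1ccc(cc1)CCc1ccc(c(C=O)c1)Oc1cccc(c1)CC2 | intermediate
14 | macrocyclic aryl formate (ring C C3–OCHO; formed in the flask) | COc1ccc2cc1Oc1ccc(cc1)CCc1ccc(c(OC=O)c1)Oc1cccc(c1)CC2 | intermediate
15 | pakyonol | COc1ccc2cc1Oc1ccc(cc1)CCc1ccc(c(O)c1)Oc1cccc(c1)CC2 | target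

Total step count: 7. Longest linear sequence: 6 steps (step 1 or step 2, then steps 3 to 7).

Steps most likely to fail

Step 6. With only one ortho formyl group as activator the ring closure may be slow at high dilution, so that intermolecular etherification to oligomers or displacement of fluoride by adventitious hydroxide overtakes it. The fallback sets out from 8 and comes back at 15. Styrene 8 is hydroborated to borane 10 as in step 5 and coupled with 4-bromo-1-fluoro-2-nitrobenzene (Pd(dppf)Cl2, anhydrous K3PO4, DMF, 50 °C) to give the nitro seco compound F1. CsF in DMF at rt and 2 mM should desilylate it to the caesium phenoxide F2 (not isolated), which should close under the much stronger ortho-nitro activation to the macrocyclic nitro compound F3. Hydrogenation (H2, Pd/C, EtOAc) should give the macrocyclic aniline F4. Diazotisation (NaNO2, H2SO4, H2O/THF, 0 °C) should give the arenediazonium hydrogen sulfate F5 (not isolated), whose hydroxylation (Cu2O, Cu(NO3)2, H2O, rt) should give 15.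

Step 5. The formyl group of 9 may be reduced by residual boron hydride, or the fluoride may be displaced by aqueous base, during the coupling. The fallback sets out from 8 and comes back at 11. A Heck reaction of 8 with 9 (Pd(OAc)2, P(o-tol)3, Et3N, DMF, 100 °C) should give the (E)-stilbene F6. Chemoselective hydrogenation of the alkene over Pd/C poisoned with diphenyl sulfide (H2, 1 atm, EtOAc, rt) should spare the aldehyde and the C–F bond and give 11.

Step 3. Oxidative addition to the electron-rich aryl bromide may be slow, leaving time for reduction of the ring B aldehyde or for protodeboronation of 6. The fallback sets out from 6 and 3 and comes back at 7. Borane 6 is coupled with the aldehyde-free bromophenol 3 (Pd(OAc)2, SPhos, aq. K3PO4, THF, 65 °C) to give 2-methoxy-5-[2-[3-(triisopropylsilyloxy)phenyl]ethyl]phenol F7. A Chan–Lam–Evans etherification with 4-formylphenylboronic acid (Cu(OAc)2 (cat.), pyridine, 4 Å molecular sieves, CH2Cl2, O2, rt) should then form the diaryl ether 7 without exposing the silyl ether to hot carbonate.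

Further compounds
F1 | step 6 | 1-fluoro-4-[2-[4-[2-methoxy-5-[2-[3-(triisopropylsilyloxy)phenyl]ethyl]phenoxy]phenyl]ethyl]-2-nitrobenzene | COc1ccc(CCc2cccc(O[Si](C(C)C)(C(C)C)C(C)C)c2)cc1Oc1ccc(CCc2ccc(F)c([N+](=O)[O-])c2)cc1
F2 | step 6 | caesium phenoxide of desilylated F1 | [Cs+].COc1ccc(CCc2cccc([O-])c2)cc1Oc1ccc(CCc2ccc(F)c([N+](=O)[O-])c2)cc1
F3 | step 6 | macrocyclic nitro compound (NO2 in place of the ring C hydroxyl of pakyonol) | COc1ccc2cc1Oc1ccc(cc1)CCc1ccc(c([N+](=O)[O-])c1)Oc1cccc(c1)CC2
F4 | step 6 | macrocyclic aniline (NH2 in place of the ring C hydroxyl of pakyonol) | COc1ccc2cc1Oc1ccc(cc1)CCc1ccc(c(N)c1)Oc1cccc(c1)CC2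
F5 | step 6 | macrocyclic arenediazonium hydrogen sulfate | COc1ccc2cc1Oc1ccc(cc1)CCc1ccc(c([N+]#N)c1)Oc1cccc(c1)CC2.OS(=O)(=O)[O-]
F6 | step 5 | (E)-2-fluoro-5-[2-[4-[2-methoxy-5-[2-[3-(triisopropylsilyloxy)phenyl]ethyl]phenoxy]phenyl]ethenyl]benzaldehyde | COc1ccc(CCc2cccc(O[Si](C(C)C)(C(C)C)C(C)C)c2)cc1Oc1ccc(/C=C/c2ccc(F)c(C=O)c2)cc1
F7 | step 3 | 2-methoxy-5-[2-[3-(triisopropylsilyloxy)phenyl]ethyl]phenol | COc1ccc(CCc2cccc(O[Si](C(C)C)(C(C)C)C(C)C)c2)cc1O
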